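**Retrosynthetic overview**

1. The target is (6S)-ε,ψ-carotene. The last disconnection is C7=C8, a Julia–Kocienski olefination between a ring A C10 tetrazolyl sulfone and the acyclic C30 aldehyde 8'-apo-ψ-caroten-8'-al. That aldehyde comes from crocetindial and a geranyl phosphonate by Horner–Wadsworth–Emmons olefination at C7'=C8'.
2. Feature used: ring A (C1–C6) has one stereocentre, C6, the ring CH that carries the polyene. C6 is stereogenic only because its ring neighbours differ: C1 is saturated and bears two methyls, C5 is the methyl-bearing sp2 carbon of C4=C5. A 2,6-dimethylcyclohexa-2,5-diene with C7 on its sp3 carbon is therefore a mirror-symmetric, prochiral image of ring A.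
3. Key disconnection: the second methyl on C1 (C17) is traced back to the carbene carbon of a diazoacetate hung from C6 through the C7 oxygen. Enantiotopic-alkene-selective intramolecular cyclopropanation forms C1–C17 and C2–C17 (cyclopropane plus six-membered lactone). Reductive C2–C17 cleavage and decarboxylation then leave the gem-dimethyl group.
4. Ring order: the carbocycle comes from Birch reduction of 2,6-dimethylbenzoic acid. Cyclopropane and lactone close together in step 5, the cyclopropane is opened in step 6 and the lactone in step 7. No ring is formed afterwards.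

Key step: step 5

Assumption: the sense in which the chiral catalyst selects between the enantiotopic alkenes of this ring-constrained diene cannot be read with confidence from open-chain homoallylic diazoacetates. The enantiomer of Rh2(MEPY)4 (dirhodium tetrakis[methyl 2-oxopyrrolidine-5-carboxylate]) that delivers lactone 7 in a pilot run is used in step 5.

Remark: carotenoid numbering is used for ring A throughout (ring C1–C6, C7 on C6, C16 and C17 on C1, C18 on C5); the carbene carbon is the future C17.

**Route**

Step 1
Reactants: 1 2,6-dimethylbenzoic acid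
Product: 2 2,6-dimethylcyclohexa-2,5-diene-1-carboxylic acid
Conditions: Li, NH3(l)/THF, −78 °C; then NH4Cl
Reagents that add atoms: none
Why: Birch reduction of a benzoic acid puts the two new hydrogens on the ipso and para carbons, so the 1,4-dihydro acid with both methyl-bearing alkenes should result; it is kept cold under argon because it rearomatises easily.

Step 2
Reactants: 2 2,6-dimethylcyclohexa-2,5-diene-1-carboxylic acid
Product: 3 (2,6-dimethylcyclohexa-2,5-dien-1-yl)methanol
Conditions: LiAlH4, Et2O, 0 °C → rt; then H2O, aq NaOH
Reagents that add atoms: none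
Why: hydride reduction of the acid, which reacts as its lithium carboxylate, should give the primary alcohol without touching the isolated alkenes or moving the skipped diene into conjugation.

Step 3
Reactants: 3 (2,6-dimethylcyclohexa-2,5-dien-1-yl)methanol; 4 bromoacetyl bromide
Product: 5 (2,6-dimethylcyclohexa-2,5-dien-1-yl)methyl 2-bromoacetate
Conditions: NaHCO3, MeCN, 0 °C
Reagents that add atoms: none
Why: O-acylation of a primary alcohol by an acyl bromide with a mild insoluble base, which keeps the diene away from strong acid or base.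

Step 4
Reactants: 5 (2,6-dimethylcyclohexa-2,5-dien-1-yl)methyl 2-bromoacetate
Product: 6 (2,6-dimethylcyclohexa-2,5-dien-1-yl)methyl 2-diazoacetate
Conditions: TsNHNHTs, DBU, THF, 0 °C
Reagents that add atoms: N,N'-ditosylhydrazine, Cc1ccc(cc1)S(=O)(=O)NNS(=O)(=O)c1ccc(C)cc1
Why: N-alkylation of the bis-sulfonyl hydrazine by the α-bromo ester followed by base-induced loss of two sulfinate ions is a standard diazoacetate synthesis that runs at 0 °C and should leave the diene alone.

Step 5
Reactants: 6 (2,6-dimethylcyclohexa-2,5-dien-1-yl)methyl 2-diazoacetate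
Product: 7 (1S,2S,6R,10R)-1,7-dimethyl-4-oxatricyclo[4.4.0.0^2,10]dec-7-en-3-one (cyclopropane-fused δ-lactone with C4=C5 intact; carotenoid numbering C1 S, C2 R, C6 R, C17 S)
Conditions: Rh2(MEPY)4 (1 mol %, the enantiomer that gives 7), CH2Cl2, 40 °C, slow addition of 6 by syringe pump
Reagents that add atoms: none
Why: Rh2(MEPY)4 expels N2 from 6 to give an electrophilic rhodium carbene that adds to one of the two trisubstituted ring alkenes in a single asynchronous [2+1] event, the closest known reaction type being the enantioselective intramolecular cyclopropanation of homoallylic diazoacetates with Rh2(MEPY)4-type chiral carboxamidate catalysts, including the desymmetrisation of dienes with enantiotopic alkenes. The cyclopropane (C1, C2, C17) closes by this [2+1] addition across C1=C2, and the six-membered lactone (C17, carbonyl C, O, C7, C6, C1) closes with it in the 6-exo sense, because C17 bonds to the proximal alkene carbon C1 while C2 stays outside the lactone ring. The three-atom tether from C6 lets the carbene reach only the ring face that carries C7, so the relative configuration at C1, C2 and C17 (both ring fusions cis, carbonyl syn to the carbocycle) is fixed by the substrate. The absolute configuration at these three centres and at C6, which becomes stereogenic without any bond being made to it once its two ring arms differ, is set by the chiral carboxamidate ligands when they select one enantiotopic alkene. Besides this group selectivity the step needs chemoselectivity against 1,5 C–H insertion into the tertiary, doubly allylic C6–H (which would close a spiro γ-lactone), against hydride abstraction at C3 with aromatisation, and against carbene dimerisation. The electron-rich trisubstituted alkenes, the known preference of homoallylic diazoacetates for alkene addition under Rh2(MEPY)4 and the slow addition of 6 are relied on here, and this competition remains the main risk of the route.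

Step 6
Reactants: 7 (1S,2S,6R,10R)-1,7-dimethyl-4-oxatricyclo[4.4.0.0^2,10]dec-7-en-3-one
Product: 8 (4aR,8aS)-4a,8-dimethyl-1,4,4a,5,6,8a-hexahydro-3H-isochromen-3-one (cis-fused δ-lactone; C17 is now a CH2 on C1)
Conditions: SmI2 (2.1 equiv), H2O, THF, 0 °C
Reagents that add atoms: none
Why: reductive cleavage of a carbonyl-activated cyclopropane, in which single-electron reduction of the six-membered lactone gives a ketyl-type radical anion whose cyclopropylcarbinyl fragmentation should break the C2–C17 bond, the one exocyclic to the lactone and aligned with the carbonyl π system (C1–C17 lies near the carbonyl plane), after which the C2 radical and the samarium enolate are reduced and protonated.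

Step 7
Reactants: 8 (4aR,8aS)-4a,8-dimethyl-1,4,4a,5,6,8a-hexahydro-3H-isochromen-3-one
Product: 11 2-[(1R,2S)-2-({[tert-butyl(dimethyl)silyl]oxy}methyl)-1,3-dimethylcyclohex-3-en-1-yl]acetic acid, via lithium hydroxy carboxylate 9 (not isolated), via silyl ester silyl ether 10 (not isolated)
Conditions: LiOH, THF/H2O, rt; evaporation; TBSCl, imidazole, DMF, rt; then K2CO3, MeOH/H2O; aq citric acid to pH 4
Reagents that add atoms: lithium hydroxide, [Li+].[OH-]; tert-butyldimethylsilyl chloride, CC(C)(C)[Si](C)(C)Cl
Why: saponification opens the lactone, silylation of the salt on both oxygens prevents relactonisation, and mild carbonate methanolysis cleaves only the labile silyl ester, so the acid with C7–OH masked as its TBS ether should be obtained (ester hydrolysis and silyl protection).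

Step 8
Reactants: 11 2-[(1R,2S)-2-({[tert-butyl(dimethyl)silyl]oxy}methyl)-1,3-dimethylcyclohex-3-en-1-yl]acetic acid
Product: 13 tert-butyl(dimethyl){[(1S)-2,6,6-trimethylcyclohex-2-en-1-yl]methoxy}silane, via thiohydroxamate ester 12 (not isolated)
Conditions: N-hydroxypyridine-2-thione, DCC, DMAP (cat.), CH2Cl2, 0 °C → rt, dark; then t-BuSH, hν (tungsten lamp), rt
Reagents that add atoms: none
Why: Barton reductive decarboxylation, in which the O-acyl thiohydroxamate fragments under visible light to a primary radical at C17 on the quaternary C1 that has no fast rearrangement path and is quenched by the thiol, turning CH2CO2H into the second methyl on C1.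

Step 9
Reactants: 13 tert-butyl(dimethyl){[(1S)-2,6,6-trimethylcyclohex-2-en-1-yl]methoxy}silane
Product: 14 [(1S)-2,6,6-trimethylcyclohex-2-en-1-yl]methanol, (S)-α-cyclogeraniol
Conditions: Bu4NF, THF, rt
Reagents that add atoms: none
Why: fluoride cleavage of the primary silyl ether (desilylation) is selective and cannot affect C6, which carries no acidifying group.

Step 10
Reactants: 14 (S)-α-cyclogeraniol
Product: 15 1-phenyl-5-({[(1S)-2,6,6-trimethylcyclohex-2-en-1-yl]methyl}sulfanyl)-1H-tetrazole
Conditions: 1-phenyl-1H-tetrazole-5-thiol, PPh3, DIAD, THF, 0 °C → rt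
Reagents that add atoms: 1-phenyl-1H-tetrazole-5-thiol, Sc1nnnn1-c1ccccc1
Why: Mitsunobu thioetherification, in which the acidic, strongly nucleophilic thiol displaces the oxyphosphonium group at the primary carbon C7 by SN2 and the neighbouring stereocentre C6 takes no part.

Step 11
Reactants: 15 1-phenyl-5-({[(1S)-2,6,6-trimethylcyclohex-2-en-1-yl]methyl}sulfanyl)-1H-tetrazole
Product: 16 1-phenyl-5-({[(1S)-2,6,6-trimethylcyclohex-2-en-1-yl]methyl}sulfonyl)-1H-tetrazole
Conditions: (NH4)6Mo7O24·4H2O (cat.), 30% H2O2, EtOH, 0 °C → rt
Reagents that add atoms: hydrogen peroxide, OO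
Why: sulfide oxidation to the sulfone by H2O2 with (NH4)6Mo7O24 as catalyst is much faster than epoxidation of an unactivated trisubstituted alkene, so C4=C5 should survive.

Step 12
Reactants: 17 geranyl bromide, (2E)-1-bromo-3,7-dimethylocta-2,6-diene
Product: 18 diethyl [(2E)-3,7-dimethylocta-2,6-dien-1-yl]phosphonate
Conditions: P(OEt)3, neat, 130 °C, EtBr distilled off
Reagents that add atoms: triethyl phosphite, CCOP(OCC)OCC
Why: Michaelis–Arbuzov reaction of a primary allylic bromide, which proceeds by direct displacement and should keep the E trisubstituted alkene.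

Step 13
Reactants: 18 diethyl [(2E)-3,7-dimethylocta-2,6-dien-1-yl]phosphonate; 19 crocetindial, (2E,4E,6E,8E,10E,12E,14E)-2,6,11,15-tetramethylhexadeca-2,4,6,8,10,12,14-heptaenedial
Product: 21 all-E 8'-apo-ψ-caroten-8'-al (C30 aldehyde whose CHO carbon is C8 of the target), via lithiated phosphonate 20 (not isolated)
Conditions: n-BuLi, THF, −78 °C; then added slowly to 19 (2 equiv) in THF, −78 → 0 °C
Reagents that add atoms: none
Why: Horner–Wadsworth–Emmons olefination, in which the allylic phosphonate anion reacts at its α carbon and should give mainly the E alkene at C7'=C8', while inverse addition to excess dialdehyde limits the reaction to one of the two equivalent formyl groups (surplus dialdehyde is recovered).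

Step 14
Reactants: 16 1-phenyl-5-({[(1S)-2,6,6-trimethylcyclohex-2-en-1-yl]methyl}sulfonyl)-1H-tetrazole; 21 all-E 8'-apo-ψ-caroten-8'-al
Product: 23 (6S)-ε,ψ-carotene, via potassium sulfonyl carbanion 22 (not isolated)
Conditions: KN(SiMe3)2, THF, −78 °C; then 21, −78 °C → rt
Reagents that add atoms: none
Why: Julia–Kocienski olefination, in which the C7 carbanion adds to the aldehyde and Smiles transfer of the tetrazolyl group with anti elimination of SO2 and tetrazolate should give the E C7=C8 alkene, while C6 is untouched because deprotonation at low temperature occurs only α to the sulfonyl group.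

**Compound list**

1 | 2,6-dimethylbenzoic acid | Cc1cccc(C)c1C(=O)O | starting material
2 | 2,6-dimethylcyclohexa-2,5-diene-1-carboxylic acid | OC(=O)C1C(C)=CCC=C1C | intermediate
3 | (2,6-dimethylcyclohexa-2,5-dien-1-yl)methanol | OCC1C(C)=CCC=C1C | intermediate
4 | bromoacetyl bromide | BrCC(Br)=O | starting material
5 | (2,6-dimethylcyclohexa-2,5-dien-1-yl)methyl 2-bromoacetate | BrCC(=O)OCC1C(C)=CCC=C1C | intermediate
6 | (2,6-dimethylcyclohexa-2,5-dien-1-yl)methyl 2-diazoacetate (achiral) | [N-]=[N+]=CC(=O)OCC1C(C)=CCC=C1C | intermediate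
7 | (1S,2S,6R,10R)-1,7-dimethyl-4-oxatricyclo[4.4.0.0^2,10]dec-7-en-3-one | O=C1OC[C@@H]2C(C)=CC[C@@H]3[C@H]1[C@]23C | intermediate
8 | (4aR,8aS)-4a,8-dimethyl-1,4,4a,5,6,8a-hexahydro-3H-isochromen-3-one | O=C1OC[C@@H]2C(C)=CCC[C@]2(C)C1 | intermediate
9 | lithium 2-[(1R,2S)-2-(hydroxymethyl)-1,3-dimethylcyclohex-3-en-1-yl]acetate | OC[C@@H]1C(C)=CCC[C@]1(C)CC(=O)[O-].[Li+] | intermediate (not isolated)
10 | tert-butyldimethylsilyl 2-[(1R,2S)-2-({[tert-butyl(dimethyl)silyl]oxy}methyl)-1,3-dimethylcyclohex-3-en-1-yl]acetate | CC(C)(C)[Si](C)(C)OC[C@@H]1C(C)=CCC[C@]1(C)CC(=O)O[Si](C)(C)C(C)(C)C | intermediate (not isolated)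
11 | 2-[(1R,2S)-2-({[tert-butyl(dimethyl)silyl]oxy}methyl)-1,3-dimethylcyclohex-3-en-1-yl]acetic acid | CC(C)(C)[Si](C)(C)OC[C@@H]1C(C)=CCC[C@]1(C)CC(=O)O | intermediate
12 | 2-thioxopyridin-1(2H)-yl 2-[(1R,2S)-2-({[tert-butyl(dimethyl)silyl]oxy}methyl)-1,3-dimethylcyclohex-3-en-1-yl]acetate | CC(C)(C)[Si](C)(C)OC[C@@H]1C(C)=CCC[C@]1(C)CC(=O)ON1C=CC=CC1=S | intermediate (not isolated)
13 | tert-butyl(dimethyl){[(1S)-2,6,6-trimethylcyclohex-2-en-1-yl]methoxy}silane | CC(C)(C)[Si](C)(C)OC[C@@H]1C(C)=CCCC1(C)C | intermediate
14 | [(1S)-2,6,6-trimethylcyclohex-2-en-1-yl]methanol, (S)-α-cyclogeraniol | OC[C@@H]1C(C)=CCCC1(C)C | intermediate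
15 | 1-phenyl-5-({[(1S)-2,6,6-trimethylcyclohex-2-en-1-yl]methyl}sulfanyl)-1H-tetrazole | c1ccc(cc1)-n1nnnc1SC[C@@H]1C(C)=CCCC1(C)C | intermediate
16 | 1-phenyl-5-({[(1S)-2,6,6-trimethylcyclohex-2-en-1-yl]methyl}sulfonyl)-1H-tetrazole | O=S(=O)(C[C@@H]1C(C)=CCCC1(C)C)c1nnnn1-c1ccccc1 | intermediate
17 | geranyl bromide, (2E)-1-bromo-3,7-dimethylocta-2,6-diene | CC(C)=CCC/C(C)=C/CBr | starting material
18 | diethyl [(2E)-3,7-dimethylocta-2,6-dien-1-yl]phosphonate | CC(C)=CCC/C(C)=C/CP(=O)(OCC)OCC | intermediate
19 | crocetindial, (2E,4E,6E,8E,10E,12E,14E)-2,6,11,15-tetramethylhexadeca-2,4,6,8,10,12,14-heptaenedial | O=C/C(C)=C/C=C/C(C)=C/C=C/C=C(C)/C=C/C=C(C)/C=O | starting material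
20 | lithium salt of the α-carbanion of 18 | [Li+].CC(C)=CCC/C(C)=C/[CH-]P(=O)(OCC)OCC | intermediate (not isolated)
21 | 8'-apo-ψ-caroten-8'-al, (2E,4E,6E,8E,10E,12E,14E,16E,18E)-2,6,11,15,19,23-hexamethyltetracosa-2,4,6,8,10,12,14,16,18,22-decaenal | CC(C)=CCC/C(C)=C/C=C/C(C)=C/C=C/C(C)=C/C=C/C=C(C)/C=C/C=C(C)/C=O | intermediate
22 | potassium salt of the α-sulfonyl carbanion of 16 | [K+].O=S(=O)([CH-][C@@H]1C(C)=CCCC1(C)C)c1nnnn1-c1ccccc1 | intermediate (not isolated)
23 | (6S)-ε,ψ-carotene | CC(C)=CCC/C(C)=C/C=C/C(C)=C/C=C/C(C)=C/C=C/C=C(C)/C=C/C=C(C)/C=C/[C@@H]1C(C)=CCCC1(C)C | target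

**Step count and risks**

Total step count: 14. Longest linear sequence: 12 (steps 1–11 and 14).

Steps most likely to fail:

Step 5. The chiral carboxamidate may discriminate poorly between the two enantiotopic alkenes, or insertion of the carbene into the doubly allylic C6–H bond, hydride abstraction with aromatisation and carbene dimerisation may outrun cyclopropanation. Fallback, which replaces asymmetric rhodium catalysis by an achiral copper carbene and a resolution: starting from diazoacetate 6, slow addition to Cu(acac)2 (copper bis(acetylacetonate), 5 mol %) in toluene at 80 °C should give racemic 1,7-dimethyl-4-oxatricyclo[4.4.0.0^2,10]dec-7-en-3-one F1. Copper carbenes add to alkenes but seldom insert into C–H bonds, and the tether alone still enforces the cis-fused connectivity. The enantiomers of F1 are separated by preparative chromatography on a cellulose tris(3,5-dimethylphenylcarbamate) stationary phase. The unwanted (1R,2R,6S,10S)-1,7-dimethyl-4-oxatricyclo[4.4.0.0^2,10]dec-7-en-3-one F2 is set aside, and the (1S,2S,6R,10R) enantiomer re-enters the route as 7.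

Step 6. Electron transfer to the lactone may be slow, the product lactone may be reduced further to a diol once its samarium enolate is protonated, or fragmentation may turn towards cleavage of the C1–C17 bond. Fallback, a two-electron dissolving-metal cleavage in which the carbonyl is stored as an enolate instead of passing through a protonated samarium ketyl: starting from lactone 7, its THF solution is added to Li (2.2 equiv) in liquid NH3 at −78 °C. Carbanion-type ring opening places the charge on the less substituted carbon C2, which ammonia protonates, and the carbonyl is held as the lithium enolate of (4aR,8aS)-4a,8-dimethyl-1,4,4a,5,6,8a-hexahydro-3H-isochromen-3-one F3, which resists further reduction. Quenching F3 with solid NH4Cl returns the route at 8.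

Step 14. The hindered, β-branched C7 carbanion may add sluggishly to the α-methyl polyenal, and E selectivity at C7=C8 may erode. Fallback, a Wittig olefination with reversed polarity: starting from alcohol 14, oxidation with Dess–Martin periodinane (NaHCO3, CH2Cl2, 0 °C) gives (1S)-2,6,6-trimethylcyclohex-2-ene-1-carbaldehyde F4, which is used at once. Aldehyde 21 is reduced with NaBH4 (THF/MeOH, 0 °C) to all-E 8'-apo-ψ-caroten-8'-ol F5. Treatment of F5 with PPh3·HBr in CH2Cl2/MeOH gives all-E (8'-apo-ψ-caroten-8'-yl)triphenylphosphonium bromide F6. F6 and F4 are heated in 1,2-epoxybutane/EtOH, where the epoxide acts as proton scavenger so that no strong base meets the epimerisable aldehyde. Iodine-catalysed photo-equilibration of the C7=C8 isomers in hexane and crystallisation return the route at the target 23.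

**Further compounds**

F1 | step 5 | racemic 1,7-dimethyl-4-oxatricyclo[4.4.0.0^2,10]dec-7-en-3-one | O=C1OCC2C(C)=CCC3C1C23C
F2 | step 5 | (1R,2R,6S,10S)-1,7-dimethyl-4-oxatricyclo[4.4.0.0^2,10]dec-7-en-3-one (unwanted antipode) | O=C1OC[C@H]2C(C)=CC[C@H]3[C@@H]1[C@@]23C
F3 | step 6 | lithium enolate of (4aR,8aS)-4a,8-dimethyl-1,4,4a,5,6,8a-hexahydro-3H-isochromen-3-one | [Li+].[O-]C=1OC[C@@H]2C(C)=CCC[C@]2(C)C=1
F4 | step 14 | (1S)-2,6,6-trimethylcyclohex-2-ene-1-carbaldehyde, (S)-α-cyclocitral | O=C[C@@H]1C(C)=CCCC1(C)C
F5 | step 14 | 8'-apo-ψ-caroten-8'-ol (all-E) | CC(C)=CCC/C(C)=C/C=C/C(C)=C/C=C/C(C)=C/C=C/C=C(C)/C=C/C=C(C)/CO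
F6 | step 14 | (all-E)-(8'-apo-ψ-caroten-8'-yl)triphenylphosphonium bromide | CC(C)=CCC/C(C)=C/C=C/C(C)=C/C=C/C(C)=C/C=C/C=C(C)/C=C/C=C(C)/C[P+](c1ccccc1)(c1ccccc1)c1ccccc1.[Br-]
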